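# Synthesis proposal for CNP0134824.1: (R)-3,8-dihydroxy-5-(4-hydroxy-2-oxo-2H-pyran-6-yl)-6-(3-methylbutyl)-3,4-dihydronaphthalen-1(2H)-one

Compound numbers are those of the list that follows the steps. Tetralone numbering (C1 ketone, C2, C3 carbinol, C4, C4a, C5–C8, C8a) is used for the target and all bicyclic intermediates.

## Analysis of the target

Target 30 is a 3,4-dihydronaphthalen-1(2H)-one in which aromatic ring A (C4a, C5–C8, C8a) is fused to carbocyclic ring B, which holds the C1 ketone, the C2 and C4 methylene groups and the C3 carbinol. Ring A is substituted at every position but C7: a 4-hydroxy-2-pyranone is bonded through its C6 to C5, a 3-methylbutyl chain sits on C6, and a phenol on C8 lies peri to the C1 carbonyl. The only stereocentre is C3, of R configuration, and the C5–pyranone axis, flanked on the pyranone side only by O and CH, should rotate freely and needs no control. The most fragile unit is the β-hydroxy ketone of ring B, because loss of water under acid, base or heat aromatizes ring B to a 1-naphthol. The 4-hydroxypyranone is a vinylogous acid whose lactone opens with hard nucleophiles. The difficulty is twofold: C3 is an isolated stereocentre with no neighbour to relay from, and C5 is flanked by C4a and C6, so the aryl–pyranone bond is hindered. The plan rests on the sequence C8a–C1(=O)–C2–C3(O)–C4–C4a of ring B: C1 and C4 hang on adjacent ring A carbons at ester and methyl oxidation level, which is an ortho-toluate, and C2–C3 is a two-carbon β-oxygenated acrylate unit.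

## Retrosynthetic reasoning

**Heteroatom unmasking (30 from 29 from 28).** The last two operations cut no C–C bond. The two benzyl ethers of 29 (on O8 and on the pyranone oxygen) leave by hydrogenolysis, and the silyl ether of 28 by buffered fluoride. Benzyl is preferred to methyl on both oxygens because a methyl vinylogous ester on the pyranone would need nucleophilic or Lewis acidic cleavage next to the β-hydroxy ketone. The gain is that both final steps are neutral or weakly acidic.

**C5–pyranone bond (28 from 22 and 27).** This bond is cut next because a pyranone is itself an acceptor for benzylic anions and cannot be carried through a strongly basic ring B construction. The cut is also convergent. The forward reaction is a Suzuki coupling of arylboronate 22 with chloropyranone 27. It has to work at a doubly ortho-substituted carbon without enolizing the β-silyloxy ketone. Partner 27 comes from O-benzylation of 26, and 26 from the self-condensation of two molecules of malonyl dichloride 23.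

**C5 functionalization (22 from 21 from 20 from 19).** The boron of 22 replaces the bromine of 21. The bromine is introduced into silyl ether 20 by electrophilic substitution, since C5 is para to the ether oxygen on C8. Silyl ether 20 is made from alcohol 19. The gain is that the ring A building block needs no substituent at C5, so an orsellinate suffices.

**Unmasking of ring B (19 from 17).** The C2 methylene of 19 is traced back to a carbon that carries a carboxyl group. The C3 hydroxyl is traced back to an oxygen tied to that carboxyl in a six-membered acylal, which gives tricycle 17. The forward reaction is acetal hydrolysis followed by decarboxylation. In 17, C2 is doubly activated, so ring B can close by a Claisen-type reaction, and the C3 oxygen is locked in a ring while the carbon skeleton is built.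

**Key disconnection (17 from 6 and 14).** The bonds C4–C3 and C2–C1 are cut. Both lie next to carbons that toluate 6 supplies at the right oxidation level, its ortho-methyl group as C4 and its ester as C1. What remains, C2–C3 with oxygen on C3 and a carboxyl on C2, is the alkene of dioxinone 14, whose acetal carbon is the only source of chirality. Cutting C1–C8a or C4–C4a instead would call for ring closure onto an arene that already bears four substituents, and the stereocentre would have to be made separately in an open chain. The forward reaction must give conjugate addition on the face opposite the tert-butyl group, then ring closure onto the ester, without expelling the C3 oxygen.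

**Toluate (6 from 3 and 5; 3 from 2 from 1; 5 from 4).** The bond between C6 of ring A and the side chain is cut. Methyl orsellinate 1 offers its 4-hydroxyl as the handle: it becomes the triflate in 2, the remaining phenol is benzylated in 3, and alkylzinc 5 (from bromide 4) is coupled. All ring A substituents of the key-step precursor then sit where 1 dictates, with no regiochemical question.

**Dioxinone (14 from 13; 13 from 10 and 11; 10 from 7 and 8).** The heterocycle is cut into formylketene 12 and pivalaldehyde 11. The ketene is released from formyl Meldrum's acid 10, made from Meldrum's acid 7 and orthoformate 8 through 9. The acetal carbon is the only stereocentre and has no chiral-pool origin, so racemate 13 is separated into its enantiomers and 14 is taken on.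

## Alternatives that were turned down

**Alternative 1:** Ring A is taken apart completely. The bonds cut are C8a–C4a (which also closes ring B) between the two alkyne ends of a silyl-capped diynone tether, and C5–C6 and C7–C8 to a terminal alkyne that brings the branched chain. In the forward direction [Rh(cod)2]BF4 with a binaphthyl bisphosphine joins the three alkynes in a [2+2+2] cyclotrimerization to give A1. In A1 a benzyldimethylsilyl group on C8 stands for the phenol, and the pyranone, as its methyl ether, is already on C5.

- For: it is the most convergent plan, with both rings formed in one step. The hindered C5–pyranone bond exists from the start, so no late coupling at a doubly ortho-substituted carbon is needed. On this point it is stronger than the chosen route.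
- Against: nothing in the substrate dictates the orientation of the terminal alkyne. The chain must end on C6, next to the pyranone-bearing C5, and not on C7, next to the silyl-bearing C8, and both neighbours are bulky, so regioisomers are to be expected. Both tether ends are substituted, which slows metallacycle formation and leaves room for self-trimerization of the terminal alkyne. The tether is a β-silyloxy ynone that eliminates easily and needs its own enantioselective synthesis of many steps. After A1, the aryl–silicon bond must be oxidized (Tamao–Fleming, fluoride and basic peroxide) and the pyranone methyl ether cleaved, both beside a β-oxy ketone that aromatizes.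
- Comparison: the chosen route takes the ring A pattern from 1 and has no orientation problem. It pays for this with three late steps (11, 12 and 15) for the C5–pyranone bond.

**Alternative 2:** The two bonds that anchor ring B on ring A, C4a–C4 and C8a–C1, are made together. An unsymmetrical aryne (alkoxy next to the triple bond), released by CsF, inserts into the bond between the methylene and the ketone carbon of an acetoacetate ester. This acyl-alkylation gives A2, with an acetyl arm (C1, C2) and an acetate arm (C4, C3).

- For: the carbon skeleton is reached quickly, and the regiochemistry is dependable because the carbon nucleophile adds to the aryne carbon remote from the alkoxy group. In speed to the bicyclic skeleton it is stronger than the chosen route.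
- Against: A2 has C3 at the ester oxidation level and no stereocentre. Claisen closure of ring B would give a 1,3-diketone that is the tautomer of a fully aromatic naphthalenediol, and converting that into the (R)-carbinol would need an enantioselective dearomatizing reduction for which no dependable chemical method exists. The detour through an aldehyde and an intramolecular aldol needs a catalyst to set C3, on an enolizable benzylic aldehyde, with a product that dehydrates. The aryne precursor takes several steps, and the C5 substitution remains to be done.
- Comparison: the chosen route creates C3 in the bond-forming step itself, under control of the acetal of 14.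

**Alternative 3:** Ring A is built onto a ready-made chiral ring B. The bonds cut are C8–C8a and C5–C4a. A 1,1-dialkoxy diene carrying the branched chain adds thermally to a bromoenone that already holds the silyloxy group on the future C3. DBU then causes dehydrohalogenation and loss of alcohol to give phenol A3.

- For: the stereocentre comes from an enantiopure ring B precursor, so no enantiomer separation is needed. On this point it is stronger than the chosen route, which discards half of 13 in step 7. The polarization of the ketene acetal fixes the orientation, and the phenol emerges free.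
- Against: the enone, with silyloxy β to the carbonyl, is one elimination away from a phenol. The aromatization step then applies base to exactly the β-silyloxy ketone that must survive. The electron-rich diene is hydrolytically fragile and needs a multi-step preparation, as does the enone. After A3, the free phenol directs halogenation to C7 as well as C5, so a protection step returns and the count is no shorter.
- Comparison: the chosen route makes ring B last and keeps the C3 oxygen locked in the acetal of 17 until the skeleton is complete.

Key step: step 8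

## Assumptions

- The enantiomer of 13 taken on from step 7 is the S form. Which fraction this is must be established once, for example by adding Me2CuLi to a sample of each and hydrolysing: the enantiomer that leads to (R)-3-hydroxybutanoic acid is found by trial, and its acetal configuration follows from whether its methyl adduct is cis or trans (NOE before hydrolysis).
- Compound 17 is drawn as the cis-fused keto tautomer. The carbon between its two carbonyl groups (C2 of the tetralone, position 4a of the tricycle) is configurationally labile and ceases to be a stereocentre in step 9.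

## Route

Step 1
Reactants: 1 methyl 2,4-dihydroxy-6-methylbenzoate
Product: 2 methyl 2-hydroxy-6-methyl-4-[(trifluoromethanesulfonyl)oxy]benzoate
Conditions: PhNTf2 (1.05 equiv), Et3N, CH2Cl2, 0 °C to rt
Reagents that add atoms: N-phenylbis(trifluoromethanesulfonimide), O=S(=O)(N(c1ccccc1)S(=O)(=O)C(F)(F)F)C(F)(F)F
Why: Phenol O-sulfonylation; the 4-hydroxyl is the more acidic one and is not held in the hydrogen bond to the ester that ties up the 2-hydroxyl, so one equivalent of the mild triflating agent should react there selectively.

Step 2
Reactants: 2 methyl 2-hydroxy-6-methyl-4-[(trifluoromethanesulfonyl)oxy]benzoate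
Product: 3 methyl 2-(benzyloxy)-6-methyl-4-[(trifluoromethanesulfonyl)oxy]benzoate
Conditions: BnBr, K2CO3, DMF, rt to 40 °C
Reagents that add atoms: benzyl bromide, BrCc1ccccc1
Why: Williamson etherification of the remaining phenol with a reactive halide; the aryl triflate should tolerate carbonate at this temperature, and capping the phenol first means no organozinc is consumed by it in step 4.

Step 3
Reactants: 4 1-bromo-3-methylbutane
Product: 5 bromo(3-methylbutyl)zinc, as a THF solution used directly
Conditions: Zn dust (activated with BrCH2CH2Br and Me3SiCl), LiCl, THF, 50 °C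
Reagents that add atoms: zinc, [Zn]
Why: Direct insertion of activated zinc into a primary alkyl bromide, assisted by LiCl, gives the alkylzinc halide, which tolerates the ester of its coupling partner.

Step 4
Reactants: 3 methyl 2-(benzyloxy)-6-methyl-4-[(trifluoromethanesulfonyl)oxy]benzoate; 5 bromo(3-methylbutyl)zinc
Product: 6 methyl 2-(benzyloxy)-6-methyl-4-(3-methylbutyl)benzoate
Conditions: Pd(dppf)Cl2 (3 mol%), THF, 60 °C
Reagents that add atoms: none
Why: Negishi coupling of an aryl triflate activated by the para ester; the wide-bite-angle bisphosphine favours reductive elimination over β-hydride elimination, so the primary chain should be transferred without isomerization.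

Step 5
Reactants: 7 2,2-dimethyl-1,3-dioxane-4,6-dione (Meldrum's acid); 8 trimethyl orthoformate
Product: 10 5-(hydroxymethylene)-2,2-dimethyl-1,3-dioxane-4,6-dione, via methoxymethylene Meldrum's acid 9 (not isolated)
Conditions: HC(OMe)3 (neat), reflux; concentrate; then 2 M HCl aq, rt
Reagents that add atoms: water, O
Why: Knoevenagel-type condensation of the active methylene with the orthoester gives the methoxymethylene compound; dilute acid hydrolyses its vinylogous ester to the enol of formyl Meldrum's acid while the ring acetal survives at room temperature.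

Step 6
Reactants: 10 5-(hydroxymethylene)-2,2-dimethyl-1,3-dioxane-4,6-dione; 11 2,2-dimethylpropanal (pivalaldehyde)
Product: 13 rac-2-tert-butyl-4H-1,3-dioxin-4-one, via formylketene 12 (not isolated)
Conditions: 11 (5 equiv), toluene, 110 °C, sealed vessel
Reagents that add atoms: none
Why: Thermal retro-[4+2] fragmentation of 10 releases formylketene, which is trapped by the carbonyl group of the non-enolizable aldehyde in a hetero-Diels–Alder reaction (acylketene plus carbonyl compound); the excess of 11 suppresses self-reaction of the ketene.

Step 7
Reactants: 13 rac-2-tert-butyl-4H-1,3-dioxin-4-one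
Product: 14 (S)-2-tert-butyl-4H-1,3-dioxin-4-one
Conditions: preparative HPLC, cellulose tris(3,5-dimethylphenylcarbamate) on silica, hexane/iPrOH, rt
Reagents that add atoms: none
Why: The acetal carbon is the only stereocentre and no chiral-pool precursor leads to it, so the enantiomers are separated on a polysaccharide stationary phase, an established way to resolve 2-tert-butyl-1,3-dioxin-4-ones; the acetal is configurationally stable and the R enantiomer is set aside.

Step 8
Reactants: 6 methyl 2-(benzyloxy)-6-methyl-4-(3-methylbutyl)benzoate; 14 (S)-2-tert-butyl-4H-1,3-dioxin-4-one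
Product: 17 (2S,4aR,10aR)-6-(benzyloxy)-2-tert-butyl-8-(3-methylbutyl)-4a,10a-dihydro-4H-naphtho[2,3-d][1,3]dioxine-4,5(10H)-dione, via benzylic lithium species 15 (not isolated), via Michael adduct lithium enolate 16 (not isolated)
Conditions: LiN(iPr)2 (1.1 equiv), THF, −78 °C; then 14 (1.2 equiv), −78 to −40 °C; AcOH, −78 °C
Reagents that add atoms: none
Why: This is a Staunton–Weinreb annulation (toluate Michael–Dieckmann sequence), known for unsaturated lactones and here run on a β-alkoxy unsaturated lactone. LiN(iPr)2 removes a proton from the ortho-methyl group of 6 to give the ester-stabilized benzylic anion 15, and this soft, delocalized carbanion should add to the oxygen-bearing alkene carbon of 14 (the future C3) and not to the lactone carbonyl, as toluate anions do with unsaturated lactones. Attack should come from the face opposite the tert-butyl group of the sofa-shaped ring, the sense found for conjugate additions to 2-tert-butyl-1,3-dioxin-4-ones, which with the S acetal places the new C–C bond so that C3 has the spatial arrangement of the R carbinol of the target. Lithium enolate 16 then attacks the neighbouring methyl ester in a 6-exo-trig Claisen (Dieckmann) closure that forms C2–C1 and ring B; the tether reaches only the enolate face that carries the benzylic carbon, so the ring fusion should be cis, and that centre is labile and removed later in any case. The lithium methoxide set free deprotonates the β-keto lactone, and the resulting doubly stabilized enolate is a poor donor for elimination. The step needs three things, conjugate rather than carbonyl addition, face selectivity, and retention of the C3 oxygen. The last is secured because the C3–O bond is a ring bond of the dioxanone and lies close to the plane of the enolate, so overlap for E1cB expulsion is poor (enolates of 2-tert-butyl-1,3-dioxan-4-ones can be alkylated at −78 °C without ring opening), and because the mixture is kept at or below −40 °C and quenched cold.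

Step 9
Reactants: 17 (2S,4aR,10aR)-6-(benzyloxy)-2-tert-butyl-8-(3-methylbutyl)-4a,10a-dihydro-4H-naphtho[2,3-d][1,3]dioxine-4,5(10H)-dione
Product: 19 (R)-8-(benzyloxy)-3-hydroxy-6-(3-methylbutyl)-3,4-dihydronaphthalen-1(2H)-one, via β-keto acid 18 (not isolated)
Conditions: 2 M HCl aq/THF (1:4), 45 °C
Reagents that add atoms: none
Why: Acid-catalysed acylal hydrolysis (the carboxylate of a β-keto acid is a good leaving group) releases pivalaldehyde, and β-keto acid 18 decarboxylates at the reaction temperature, which turns C2 into a methylene group; C3 is not touched, and dilute acid at moderate temperature should leave the β-hydroxy ketone and the benzyl ether intact.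

Step 10
Reactants: 19 (R)-8-(benzyloxy)-3-hydroxy-6-(3-methylbutyl)-3,4-dihydronaphthalen-1(2H)-one
Product: 20 (R)-8-(benzyloxy)-3-[(tert-butyldimethylsilyl)oxy]-6-(3-methylbutyl)-3,4-dihydronaphthalen-1(2H)-one
Conditions: TBSCl, imidazole, DMF, rt
Reagents that add atoms: tert-butyldimethylsilyl chloride, CC(C)(C)[Si](C)(C)Cl
Why: Standard silylation of a secondary alcohol under weakly basic conditions; the silyl ether blocks retro-aldol cleavage and palladium-mediated oxidation of the carbinol in steps 12 and 15.

Step 11
Reactants: 20 (R)-8-(benzyloxy)-3-[(tert-butyldimethylsilyl)oxy]-6-(3-methylbutyl)-3,4-dihydronaphthalen-1(2H)-one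
Product: 21 (R)-8-(benzyloxy)-5-bromo-3-[(tert-butyldimethylsilyl)oxy]-6-(3-methylbutyl)-3,4-dihydronaphthalen-1(2H)-one
Conditions: NBS (1.05 equiv), MeCN, 0 °C, dark
Reagents that add atoms: N-bromosuccinimide, O=C1CCC(=O)N1Br
Why: Electrophilic aromatic bromination; C5 is para to the benzyloxy group and ortho to two alkyl groups, while C7 is ortho to the ether and shielded by its benzyl group, so substitution should occur at C5, and in acetonitrile in the dark the ionic pathway should win over radical or ketone α-bromination.

Step 12
Reactants: 21 (R)-8-(benzyloxy)-5-bromo-3-[(tert-butyldimethylsilyl)oxy]-6-(3-methylbutyl)-3,4-dihydronaphthalen-1(2H)-one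
Product: 22 (R)-8-(benzyloxy)-3-[(tert-butyldimethylsilyl)oxy]-6-(3-methylbutyl)-5-(4,4,5,5-tetramethyl-1,3,2-dioxaborolan-2-yl)-3,4-dihydronaphthalen-1(2H)-one
Conditions: B2pin2, KOAc, Pd2(dba)3 (2.5 mol%), XPhos (10 mol%), 1,4-dioxane, 80 °C
Reagents that add atoms: bis(pinacolato)diboron, CC1(C)OB(OC1(C)C)B1OC(C)(C)C(C)(C)O1
Why: Miyaura borylation; the bulky electron-rich monophosphine allows oxidative addition and transmetalation at the doubly ortho-substituted bromide, and potassium acetate is too weak a base to enolize the ketone.

Step 13
Reactants: 23 propanedioyl dichloride (malonyl dichloride, 2 equiv)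
Product: 26 6-chloro-4-hydroxy-2H-pyran-2-one, via pyranone carbonyl chloride 24 (not isolated), via pyranone carboxylic acid 25 (not isolated)
Conditions: 23 (neat), 20 to 40 °C, several days, HCl vented; then H2O, 1,4-dioxane, 60 °C
Reagents that add atoms: propanedioyl dichloride (the second molecule of 23), O=C(Cl)CC(=O)Cl
Why: Self-condensation of malonyl dichloride, a known slow reaction of the neat liquid: the methylene carbon of one molecule is acylated by a second molecule (directly or through chlorocarbonylketene), and the enol oxygen of the terminal acid chloride of the new chain closes onto a chlorocarbonyl group, so that two HCl are lost and 6-chloro-4-hydroxy-2-oxo-2H-pyran-3-carbonyl chloride 24 results; water converts the acid chloride into vinylogous β-keto acid 25, which decarboxylates on warming.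

Step 14
Reactants: 26 6-chloro-4-hydroxy-2H-pyran-2-one
Product: 27 4-(benzyloxy)-6-chloro-2H-pyran-2-one
Conditions: BnOH, PPh3, DIAD, THF, 0 °C to rt
Reagents that add atoms: benzyl alcohol, OCc1ccccc1
Why: Mitsunobu etherification; the 4-hydroxyl is a vinylogous carboxylic acid, a good pronucleophile that is alkylated on oxygen, and the neutral conditions leave the vinylogous acid chloride at C6 alone.

Step 15
Reactants: 22 (R)-8-(benzyloxy)-3-[(tert-butyldimethylsilyl)oxy]-6-(3-methylbutyl)-5-(4,4,5,5-tetramethyl-1,3,2-dioxaborolan-2-yl)-3,4-dihydronaphthalen-1(2H)-one; 27 4-(benzyloxy)-6-chloro-2H-pyran-2-one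
Product: 28 (R)-8-(benzyloxy)-5-[4-(benzyloxy)-2-oxo-2H-pyran-6-yl]-3-[(tert-butyldimethylsilyl)oxy]-6-(3-methylbutyl)-3,4-dihydronaphthalen-1(2H)-one
Conditions: Pd(OAc)2 (5 mol%), SPhos (10 mol%), K3PO4, toluene/H2O (10:1), 50 °C
Reagents that add atoms: none
Why: Suzuki coupling; the C6–Cl bond of the pyranone is a vinylogous acyl chloride and should add readily to zerovalent palladium, the SPhos ligand is suited to doubly ortho-substituted arylboron partners, and phosphate in a two-phase mixture at moderate temperature is chosen to spare the lactone and the β-silyloxy ketone; the new axis has no stereochemical consequence.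

Step 16
Reactants: 28 (R)-8-(benzyloxy)-5-[4-(benzyloxy)-2-oxo-2H-pyran-6-yl]-3-[(tert-butyldimethylsilyl)oxy]-6-(3-methylbutyl)-3,4-dihydronaphthalen-1(2H)-one
Product: 29 (R)-8-(benzyloxy)-5-[4-(benzyloxy)-2-oxo-2H-pyran-6-yl]-3-hydroxy-6-(3-methylbutyl)-3,4-dihydronaphthalen-1(2H)-one
Conditions: HF·pyridine, pyridine, THF, 0 °C to rt
Reagents that add atoms: none
Why: Cleavage of the silyl ether by buffered, slightly acidic fluoride, which avoids the basic conditions under which the β-hydroxy ketone could eliminate; C3 is not involved.

Step 17
Reactants: 29 (R)-8-(benzyloxy)-5-[4-(benzyloxy)-2-oxo-2H-pyran-6-yl]-3-hydroxy-6-(3-methylbutyl)-3,4-dihydronaphthalen-1(2H)-one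
Product: 30 (R)-3,8-dihydroxy-5-(4-hydroxy-2-oxo-2H-pyran-6-yl)-6-(3-methylbutyl)-3,4-dihydronaphthalen-1(2H)-one
Conditions: H2 (1 atm), 10% Pd/C, EtOAc, rt
Reagents that add atoms: none
Why: Hydrogenolysis of the aryl benzyl ether and of the benzyl vinylogous ester under neutral conditions; the reaction is stopped after uptake of two equivalents of hydrogen so that the aryl ketone and the pyranone double bonds are not reduced.

## Compound list

1 | methyl 2,4-dihydroxy-6-methylbenzoate (methyl orsellinate) | COC(=O)c1c(C)cc(O)cc1O | starting material
2 | methyl 2-hydroxy-6-methyl-4-[(trifluoromethanesulfonyl)oxy]benzoate | COC(=O)c1c(C)cc(OS(=O)(=O)C(F)(F)F)cc1O | intermediate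
3 | methyl 2-(benzyloxy)-6-methyl-4-[(trifluoromethanesulfonyl)oxy]benzoate | COC(=O)c1c(C)cc(OS(=O)(=O)C(F)(F)F)cc1OCc1ccccc1 | intermediate
4 | 1-bromo-3-methylbutane | CC(C)CCBr | starting material
5 | bromo(3-methylbutyl)zinc | CC(C)CC[Zn]Br | intermediate
6 | methyl 2-(benzyloxy)-6-methyl-4-(3-methylbutyl)benzoate | COC(=O)c1c(C)cc(CCC(C)C)cc1OCc1ccccc1 | intermediate
7 | 2,2-dimethyl-1,3-dioxane-4,6-dione (Meldrum's acid) | CC1(C)OC(=O)CC(=O)O1 | starting material
8 | trimethyl orthoformate | COC(OC)OC | starting material
9 | 5-(methoxymethylene)-2,2-dimethyl-1,3-dioxane-4,6-dione | COC=C1C(=O)OC(C)(C)OC1=O | intermediate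
10 | 5-(hydroxymethylene)-2,2-dimethyl-1,3-dioxane-4,6-dione | OC=C1C(=O)OC(C)(C)OC1=O | intermediate
11 | 2,2-dimethylpropanal (pivalaldehyde) | CC(C)(C)C=O | starting material
12 | formylketene (3-oxoprop-2-enal) | O=CC=C=O | intermediate
13 | rac-2-tert-butyl-4H-1,3-dioxin-4-one | CC(C)(C)C1OC=CC(=O)O1 | intermediate
14 | (S)-2-tert-butyl-4H-1,3-dioxin-4-one | CC(C)(C)[C@H]1OC=CC(=O)O1 | intermediate
15 | methyl 2-(benzyloxy)-6-(lithiomethyl)-4-(3-methylbutyl)benzoate | [Li]Cc1cc(CCC(C)C)cc(OCc2ccccc2)c1C(=O)OC | intermediate
16 | lithium enolate of methyl 2-(benzyloxy)-6-{[(2S,4R)-2-tert-butyl-6-oxo-1,3-dioxan-4-yl]methyl}-4-(3-methylbutyl)benzoate | [Li]OC1=C[C@@H](Cc2cc(CCC(C)C)cc(OCc3ccccc3)c2C(=O)OC)O[C@H](C(C)(C)C)O1 | intermediate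
17 | (2S,4aR,10aR)-6-(benzyloxy)-2-tert-butyl-8-(3-methylbutyl)-4a,10a-dihydro-4H-naphtho[2,3-d][1,3]dioxine-4,5(10H)-dione (cis-fused; position 4a labile) | c1ccccc1COc1cc(CCC(C)C)cc2c1C(=O)[C@@H]1C(=O)O[C@@H](C(C)(C)C)O[C@@H]1C2 | intermediate
18 | (2R,3R)-8-(benzyloxy)-3-hydroxy-6-(3-methylbutyl)-1-oxo-1,2,3,4-tetrahydronaphthalene-2-carboxylic acid | c1ccccc1COc1cc(CCC(C)C)cc2c1C(=O)[C@H](C(=O)O)[C@H](O)C2 | intermediate
19 | (R)-8-(benzyloxy)-3-hydroxy-6-(3-methylbutyl)-3,4-dihydronaphthalen-1(2H)-one | c1ccccc1COc1cc(CCC(C)C)cc2c1C(=O)C[C@H](O)C2 | intermediate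
20 | (R)-8-(benzyloxy)-3-[(tert-butyldimethylsilyl)oxy]-6-(3-methylbutyl)-3,4-dihydronaphthalen-1(2H)-one | c1ccccc1COc1cc(CCC(C)C)cc2c1C(=O)C[C@H](O[Si](C)(C)C(C)(C)C)C2 | intermediate
21 | (R)-8-(benzyloxy)-5-bromo-3-[(tert-butyldimethylsilyl)oxy]-6-(3-methylbutyl)-3,4-dihydronaphthalen-1(2H)-one | c1ccccc1COc1cc(CCC(C)C)c(Br)c2c1C(=O)C[C@H](O[Si](C)(C)C(C)(C)C)C2 | intermediate
22 | (R)-8-(benzyloxy)-3-[(tert-butyldimethylsilyl)oxy]-6-(3-methylbutyl)-5-(4,4,5,5-tetramethyl-1,3,2-dioxaborolan-2-yl)-3,4-dihydronaphthalen-1(2H)-one | c1ccccc1COc1cc(CCC(C)C)c(B3OC(C)(C)C(C)(C)O3)c2c1C(=O)C[C@H](O[Si](C)(C)C(C)(C)C)C2 | intermediate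
23 | propanedioyl dichloride (malonyl dichloride) | O=C(Cl)CC(=O)Cl | starting material
24 | 6-chloro-4-hydroxy-2-oxo-2H-pyran-3-carbonyl chloride | O=C(Cl)c1c(O)cc(Cl)oc1=O | intermediate
25 | 6-chloro-4-hydroxy-2-oxo-2H-pyran-3-carboxylic acid | O=C(O)c1c(O)cc(Cl)oc1=O | intermediate
26 | 6-chloro-4-hydroxy-2H-pyran-2-one | Oc1cc(Cl)oc(=O)c1 | intermediate
27 | 4-(benzyloxy)-6-chloro-2H-pyran-2-one | Clc1cc(OCc2ccccc2)cc(=O)o1 | intermediate
28 | (R)-8-(benzyloxy)-5-[4-(benzyloxy)-2-oxo-2H-pyran-6-yl]-3-[(tert-butyldimethylsilyl)oxy]-6-(3-methylbutyl)-3,4-dihydronaphthalen-1(2H)-one | c1ccccc1COc1cc(CCC(C)C)c(-c3cc(OCc4ccccc4)cc(=O)o3)c2c1C(=O)C[C@H](O[Si](C)(C)C(C)(C)C)C2 | intermediate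
29 | (R)-8-(benzyloxy)-5-[4-(benzyloxy)-2-oxo-2H-pyran-6-yl]-3-hydroxy-6-(3-methylbutyl)-3,4-dihydronaphthalen-1(2H)-one | c1ccccc1COc1cc(CCC(C)C)c(-c3cc(OCc4ccccc4)cc(=O)o3)c2c1C(=O)C[C@H](O)C2 | intermediate
30 | (R)-3,8-dihydroxy-5-(4-hydroxy-2-oxo-2H-pyran-6-yl)-6-(3-methylbutyl)-3,4-dihydronaphthalen-1(2H)-one | CC(C)CCc1cc(O)c2c(c1-c1cc(O)cc(=O)o1)C[C@@H](O)CC2=O | target

## Step count and risk assessment

Total step count: 17. Longest linear sequence: 11 steps (steps 1, 2, 4, 8, 9, 10, 11, 12, 15, 16, 17 from 1, or steps 5, 6, 7, 8, 9, 10, 11, 12, 15, 16, 17 from 7 and 8).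

**Step 8 (key step).** The most likely failure is ring-opening β-elimination of the dioxanone enolate, before or after the Claisen closure. This expels the acetal oxygen from C3 and leads to aromatization of ring B; it would take over if closure onto the hindered methyl ester is slow enough that the mixture must be warmed. Lesser risks are attack at the lactone carbonyl instead of conjugate addition, erosion of face selectivity with a lithium nucleophile, and self-condensation of the toluate anion. The fallback closes ring B by a Dieckmann condensation on an open chain whose carbinol is set by hydrogenation; it sets out from 6 and comes back at 19. Lithiated 6 is quenched with CO2 to give the arylacetic acid 2-[3-(benzyloxy)-2-(methoxycarbonyl)-5-(3-methylbutyl)phenyl]acetic acid F1. Activation with 1,1'-carbonyldiimidazole and reaction with Mg(O2CCH2CO2tBu)2 (Masamune chain extension) gives the β-keto ester tert-butyl 4-[3-(benzyloxy)-2-(methoxycarbonyl)-5-(3-methylbutyl)phenyl]-3-oxobutanoate F2. Noyori hydrogenation with RuCl2[(R)-BINAP] should give the β-hydroxy ester tert-butyl (3R)-4-[3-(benzyloxy)-2-(methoxycarbonyl)-5-(3-methylbutyl)phenyl]-3-hydroxybutanoate F3. Because its hydroxyl could lactonize onto the aryl ester under base, F3 is silylated without delay (TBSOTf, 2,6-lutidine, −78 °C) to the silyl ether tert-butyl (3R)-4-[3-(benzyloxy)-2-(methoxycarbonyl)-5-(3-methylbutyl)phenyl]-3-[(tert-butyldimethylsilyl)oxy]butanoate F4. LiN(iPr)2 (2.2 equiv) at −78 °C forms the tert-butyl ester enolate, whose β-silyloxy group is a poor leaving group at this temperature, and the enolate closes onto the aryl methyl ester to give the β-keto ester tert-butyl (3R)-8-(benzyloxy)-3-[(tert-butyldimethylsilyl)oxy]-6-(3-methylbutyl)-1-oxo-1,2,3,4-tetrahydronaphthalene-2-carboxylate F5. Aqueous trifluoroacetic acid removes the tert-butyl and silyl groups, and the β-keto acid decarboxylates to 19.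

**Step 9.** Acid-promoted dehydration of the freshly released β-hydroxy ketone could compete with acetal hydrolysis, because the elimination product tautomerizes to a naphthol and is irreversible. The fallback avoids acid and sets out from 17, coming back at 20. Transesterification with allyl alcohol and catalytic 4-(dimethylamino)pyridine in toluene opens the acylal to the allyl β-keto ester prop-2-en-1-yl (3R)-8-(benzyloxy)-3-hydroxy-6-(3-methylbutyl)-1-oxo-1,2,3,4-tetrahydronaphthalene-2-carboxylate F6. Silylation with TBSCl and imidazole gives its silyl ether prop-2-en-1-yl (3R)-8-(benzyloxy)-3-[(tert-butyldimethylsilyl)oxy]-6-(3-methylbutyl)-1-oxo-1,2,3,4-tetrahydronaphthalene-2-carboxylate F7. Pd(PPh3)4 with morpholine at room temperature then removes the allyl group with decarboxylation under neutral conditions to give 20.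

**Step 15.** Base-induced enolization of the β-silyloxy ketone, followed by loss of silanolate and aromatization, could compete with a slow transmetalation at the hindered boronate. Protodeboronation and opening of the pyranone lactone by hydroxide are further risks. The fallback removes the enolizable ketone for the duration of the palladium steps; it sets out from 21 and comes back at 28. NaBH4 reduces the ketone to the C1 carbinol (3R)-8-(benzyloxy)-5-bromo-3-[(tert-butyldimethylsilyl)oxy]-6-(3-methylbutyl)-1,2,3,4-tetrahydronaphthalen-1-ol F8, as a mixture of C1 epimers. Miyaura borylation gives the boronate (3R)-8-(benzyloxy)-3-[(tert-butyldimethylsilyl)oxy]-6-(3-methylbutyl)-5-(4,4,5,5-tetramethyl-1,3,2-dioxaborolan-2-yl)-1,2,3,4-tetrahydronaphthalen-1-ol F9. Suzuki coupling with 27 gives the biaryl alcohol 4-(benzyloxy)-6-[(7R)-4-(benzyloxy)-7-[(tert-butyldimethylsilyl)oxy]-5-hydroxy-2-(3-methylbutyl)-5,6,7,8-tetrahydronaphthalen-1-yl]-2H-pyran-2-one F10. MnO2 oxidizes the benzylic alcohol back to the ketone 28.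

**Step 11.** Attack at C7 (ortho to the ether) alongside C5 would give isomers that are hard to separate at this late stage, and α-bromination of the ketone or acid-induced loss of the silyl group by adventitious HBr could also occur. The fallback moves the bromination to the toluate, where no ketone or silyl ether is present and isomers can be removed early; it sets out from 6 and comes back at 21. NBS in acetonitrile gives the bromotoluate methyl 6-(benzyloxy)-3-bromo-2-methyl-4-(3-methylbutyl)benzoate F11. Annulation with 14 under the conditions of step 8 gives the bromo tricycle (2S,4aR,10aR)-6-(benzyloxy)-9-bromo-2-tert-butyl-8-(3-methylbutyl)-4a,10a-dihydro-4H-naphtho[2,3-d][1,3]dioxine-4,5(10H)-dione F12. Acid hydrolysis with decarboxylation gives the bromo alcohol (R)-8-(benzyloxy)-5-bromo-3-hydroxy-6-(3-methylbutyl)-3,4-dihydronaphthalen-1(2H)-one F13, and silylation gives 21.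

**Step 6.** Formylketene may react with itself or with the enol of 10 faster than with the hindered, volatile aldehyde, which would leave little dioxinone. The fallback builds the ring first and introduces the double bond afterwards; it sets out from 11 and comes back at 13. Acid-catalysed acetalization of 3-hydroxypropanoic acid with 11 (TsOH, azeotropic removal of water) gives the saturated acetal rac-2-tert-butyl-1,3-dioxan-4-one F14. Radical bromination with NBS and a little azobisisobutyronitrile gives the bromide rac-6-bromo-2-tert-butyl-1,3-dioxan-4-one F15, which with Et3N eliminates to 13.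

## Further compounds

F1 | step 8 | 2-[3-(benzyloxy)-2-(methoxycarbonyl)-5-(3-methylbutyl)phenyl]acetic acid | COC(=O)c1c(CC(=O)O)cc(CCC(C)C)cc1OCc1ccccc1
F2 | step 8 | tert-butyl 4-[3-(benzyloxy)-2-(methoxycarbonyl)-5-(3-methylbutyl)phenyl]-3-oxobutanoate | COC(=O)c1c(CC(=O)CC(=O)OC(C)(C)C)cc(CCC(C)C)cc1OCc1ccccc1
F3 | step 8 | tert-butyl (3R)-4-[3-(benzyloxy)-2-(methoxycarbonyl)-5-(3-methylbutyl)phenyl]-3-hydroxybutanoate | COC(=O)c1c(C[C@@H](O)CC(=O)OC(C)(C)C)cc(CCC(C)C)cc1OCc1ccccc1
F4 | step 8 | tert-butyl (3R)-4-[3-(benzyloxy)-2-(methoxycarbonyl)-5-(3-methylbutyl)phenyl]-3-[(tert-butyldimethylsilyl)oxy]butanoate | COC(=O)c1c(C[C@@H](O[Si](C)(C)C(C)(C)C)CC(=O)OC(C)(C)C)cc(CCC(C)C)cc1OCc1ccccc1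
F5 | step 8 | tert-butyl (3R)-8-(benzyloxy)-3-[(tert-butyldimethylsilyl)oxy]-6-(3-methylbutyl)-1-oxo-1,2,3,4-tetrahydronaphthalene-2-carboxylate (C2 epimers) | CC(C)(C)OC(=O)C1C(=O)c2c(OCc3ccccc3)cc(CCC(C)C)cc2C[C@H]1O[Si](C)(C)C(C)(C)C
F6 | step 9 | prop-2-en-1-yl (3R)-8-(benzyloxy)-3-hydroxy-6-(3-methylbutyl)-1-oxo-1,2,3,4-tetrahydronaphthalene-2-carboxylate (C2 epimers) | C=CCOC(=O)C1C(=O)c2c(OCc3ccccc3)cc(CCC(C)C)cc2C[C@H]1O
F7 | step 9 | prop-2-en-1-yl (3R)-8-(benzyloxy)-3-[(tert-butyldimethylsilyl)oxy]-6-(3-methylbutyl)-1-oxo-1,2,3,4-tetrahydronaphthalene-2-carboxylate (C2 epimers) | C=CCOC(=O)C1C(=O)c2c(OCc3ccccc3)cc(CCC(C)C)cc2C[C@H]1O[Si](C)(C)C(C)(C)C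
F8 | step 15 | (3R)-8-(benzyloxy)-5-bromo-3-[(tert-butyldimethylsilyl)oxy]-6-(3-methylbutyl)-1,2,3,4-tetrahydronaphthalen-1-ol (C1 epimers) | c1ccccc1COc1cc(CCC(C)C)c(Br)c2c1C(O)C[C@H](O[Si](C)(C)C(C)(C)C)C2
F9 | step 15 | (3R)-8-(benzyloxy)-3-[(tert-butyldimethylsilyl)oxy]-6-(3-methylbutyl)-5-(4,4,5,5-tetramethyl-1,3,2-dioxaborolan-2-yl)-1,2,3,4-tetrahydronaphthalen-1-ol (C1 epimers) | c1ccccc1COc1cc(CCC(C)C)c(B3OC(C)(C)C(C)(C)O3)c2c1C(O)C[C@H](O[Si](C)(C)C(C)(C)C)C2
F10 | step 15 | 4-(benzyloxy)-6-[(7R)-4-(benzyloxy)-7-[(tert-butyldimethylsilyl)oxy]-5-hydroxy-2-(3-methylbutyl)-5,6,7,8-tetrahydronaphthalen-1-yl]-2H-pyran-2-one (C5 epimers of the tetrahydronaphthalene) | c1ccccc1COc1cc(CCC(C)C)c(-c3cc(OCc4ccccc4)cc(=O)o3)c2c1C(O)C[C@H](O[Si](C)(C)C(C)(C)C)C2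
F11 | step 11 | methyl 6-(benzyloxy)-3-bromo-2-methyl-4-(3-methylbutyl)benzoate | COC(=O)c1c(C)c(Br)c(CCC(C)C)cc1OCc1ccccc1
F12 | step 11 | (2S,4aR,10aR)-6-(benzyloxy)-9-bromo-2-tert-butyl-8-(3-methylbutyl)-4a,10a-dihydro-4H-naphtho[2,3-d][1,3]dioxine-4,5(10H)-dione | c1ccccc1COc1cc(CCC(C)C)c(Br)c2c1C(=O)[C@@H]1C(=O)O[C@@H](C(C)(C)C)O[C@@H]1C2
F13 | step 11 | (R)-8-(benzyloxy)-5-bromo-3-hydroxy-6-(3-methylbutyl)-3,4-dihydronaphthalen-1(2H)-one | c1ccccc1COc1cc(CCC(C)C)c(Br)c2c1C(=O)C[C@H](O)C2
F14 | step 6 | rac-2-tert-butyl-1,3-dioxan-4-one | CC(C)(C)C1OCCC(=O)O1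
F15 | step 6 | rac-6-bromo-2-tert-butyl-1,3-dioxan-4-one | CC(C)(C)C1OC(Br)CC(=O)O1
A1 | alternative 1 | (R)-8-(benzyldimethylsilyl)-3-(tert-butyldimethylsilyloxy)-5-(4-methoxy-2-oxo-2H-pyran-6-yl)-6-(3-methylbutyl)-3,4-dihydronaphthalen-1(2H)-one | C[Si](C)(Cc1ccccc1)c1cc(CCC(C)C)c(-c2cc(OC)cc(=O)o2)c2c1C(=O)C[C@H](O[Si](C)(C)C(C)(C)C)C2
A2 | alternative 2 | methyl 2-[2-acetyl-3-methoxy-5-(3-methylbutyl)phenyl]acetate | COC(=O)Cc1cc(CCC(C)C)cc(OC)c1C(C)=O
A3 | alternative 3 | (R)-3-(tert-butyldimethylsilyloxy)-8-hydroxy-6-(3-methylbutyl)-3,4-dihydronaphthalen-1(2H)-one | CC(C)CCc1cc(O)c2c(c1)C[C@@H](O[Si](C)(C)C(C)(C)C)CC2=O
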